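Retrosynthesis (oxolane numbering O1, C2 = CH2, C3 = CH–C(=O)Ar, C4 = CH–CH2OH, C5 = CH–Ar): cut O–Si; then, as one event, the aryl–C(=O) bond and the ring O1–C2 bond; then the lactone acyl–O and the C4–C5 bonds; then C–B, O–acetyl and the Morita–Baylis–Hillman C–C bond.
Enabling feature: O1 sits on the β-carbon (C2) and on the γ-carbon (C5) of the ketone, so the oxolane is the oxa-Michael isomer of a γ-hydroxy α-methylene aryl ketone; its masked form is an α-methylene-γ-butyrolactone in which the future ketone carbon is the lactone carbonyl, C2 the exocyclic CH2 and O1 the lactone oxygen.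
Forward: Baylis–Hillman adduct → 2-(ethoxycarbonyl)allylboronate → γ-butyrolactone ring (allylboration/lactonisation with 3,4,5-trimethoxybenzaldehyde) → 3,4,5-trimethoxyphenyllithium opens the lactone and the freed benzylic oxygen closes the oxolane (lactone-to-oxolane ring switch) → desilylation.
Stereochemistry: C5 and C4 (cis) come from the chiral phosphoric acid-catalysed, chair-controlled syn-allylboration; C3 comes from stereoconvergent thermodynamic protonation α to the new ketone (aroyl trans to the C4 and C5 substituents).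
Key step: step 5

Assumption: (S)-TRIP [(S)-3,3′-bis(2,4,6-triisopropylphenyl)-1,1′-binaphthyl-2,2′-diyl hydrogen phosphate] is taken to direct the boronate to the Si face of the aldehyde, the (R)-acid being known to give Re-face attack with allyl pinacolboronates; if the sense is reversed for this ester-bearing boronate, the (R)-acid is used.

Step 1
Reactants: 1 (tert-butyldimethylsilyloxy)acetaldehyde; 2 ethyl acrylate
Product: 3 ethyl 4-[(tert-butyldimethylsilyl)oxy]-3-hydroxy-2-methylidenebutanoate (racemic)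
Conditions: DABCO (0.5 equiv), 1,4-dioxane/H2O (1:1), rt
Reagents that add atoms: none
Why: Morita–Baylis–Hillman reaction, in which the DABCO–acrylate zwitterion adds to the unhindered α-silyloxy aldehyde; the carbinol centre forms racemic and is erased in step 3.

Step 2
Reactants: 3 ethyl 4-[(tert-butyldimethylsilyl)oxy]-3-hydroxy-2-methylidenebutanoate
Product: 4 ethyl 3-acetoxy-4-[(tert-butyldimethylsilyl)oxy]-2-methylidenebutanoate (racemic)
Conditions: Ac2O, pyridine, DMAP (cat.), CH2Cl2, 0 °C
Reagents that add atoms: acetic anhydride CC(=O)OC(C)=O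
Why: DMAP-catalysed O-acylation turns the secondary allylic hydroxyl into the leaving group for allylic substitution; 0 °C avoids a 1,3-acetate shift.

Step 3
Reactants: 4 ethyl 3-acetoxy-4-[(tert-butyldimethylsilyl)oxy]-2-methylidenebutanoate
Product: 5 ethyl (2E)-4-[(tert-butyldimethylsilyl)oxy]-2-[(4,4,5,5-tetramethyl-1,3,2-dioxaborolan-2-yl)methyl]but-2-enoate (CH2OTBS cis to CH2Bpin)
Conditions: B2pin2, CuCl (10 mol %), KOAc, DMF, rt
Reagents that add atoms: bis(pinacolato)diboron CC1(C)OB(OC1(C)C)B1OC(C)(C)C(C)(C)O1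
Why: Copper(I)-catalysed allylic (SN2′) borylation of a Morita–Baylis–Hillman acetate by boryl-cupration of the acrylate terminus and β-acetoxy elimination; the elimination should place CH2OTBS trans to the ester, the arrangement of least allylic strain.

Step 4
Reactants: 5 ethyl (2E)-4-[(tert-butyldimethylsilyl)oxy]-2-[(pinacolboryl)methyl]but-2-enoate; 6 3,4,5-trimethoxybenzaldehyde
Product: 9 (4S,5S)-4-{[(tert-butyldimethylsilyl)oxy]methyl}-3-methylidene-5-(3,4,5-trimethoxyphenyl)oxolan-2-one (cis lactone), via borate ester 7 (not isolated), via hydroxy ester 8 (not isolated)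
Conditions: (S)-TRIP (10 mol %), toluene, rt → 40 °C; then H2O (2 equiv), PPTS (10 mol %), 45 °C
Reagents that add atoms: none
Why: Chiral phosphoric acid-catalysed allylboration through a closed chair transition state, in which the γ-substituent cis to CH2B sits axial and gives the syn adduct while the (S)-acid, bound to the boronate oxygen and the formyl C–H, exposes the Si face and sets the (S)-carbinol; lactonisation by acyl substitution under PPTS does not break the benzylic C–O bond and gives the cis lactone.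

Step 5
Reactants: 9 (4S,5S)-4-{[(tert-butyldimethylsilyl)oxy]methyl}-3-methylidene-5-(3,4,5-trimethoxyphenyl)oxolan-2-one; 10 5-bromo-1,2,3-trimethoxybenzene
Product: 15 {(3R,4S,5S)-4-{[(tert-butyldimethylsilyl)oxy]methyl}-5-(3,4,5-trimethoxyphenyl)oxolan-3-yl}(3,4,5-trimethoxyphenyl)methanone, via aryllithium 11 (not isolated), via lithium hemiketal 12 (not isolated), via hydroxy enone 13 (not isolated), via enolate 14 (not isolated)
Conditions: 10 (1.1 equiv), n-BuLi (1.05 equiv), THF, −78 °C; then 9, −78 °C; then t-BuOH (3 equiv), KOt-Bu (10 mol %), −78 °C → rt; AcOH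
Reagents that add atoms: none
Why: Proposed new method: the aryllithium adds 1,2 to the lactone carbonyl and the lithium hemiketal 12 persists at −78 °C, so that only one aryl group enters; on warming with t-BuOH/KOt-Bu, 12 collapses to the aryl vinyl ketone 13 with release of the benzylic alkoxide, which adds to the exocyclic CH2 terminus to give enolate 14, protonated to 15. The closest known reaction types are the aryllithium opening of γ-lactones to lactols or γ-hydroxy ketones and the alkoxide-mediated 5-endo-trig cyclisation of homoallylic alcohols carrying a sulfonyl group on the internal alkene carbon to 3-sulfonyl tetrahydrofurans. The lactone ring opens by retro-5-exo-trig collapse of the hemiketal and the oxolane ring closes in the 5-endo-trig mode (intramolecular oxa-Michael addition, O1–C2 bond); this strained mode should be attainable because the competing 5-exo-trig attack on the ketone only re-forms 12 reversibly, the β-alkoxy ketone is the thermodynamic sink, and an aryl vinyl ketone with a free CH2 terminus is a stronger acceptor than a vinyl sulfone. The one new stereocentre, C3, is set under thermodynamic control: enolate 14 is planar at C3 and the ketone keeps equilibrating under the alkoxide, so both protonation faces converge on the isomer with the aroyl group trans to the C4 and C5 substituents, which stay cis because their bonds are not touched. The step needs 1,2- before 1,4-addition (hard aryllithium at −78 °C, none left when the enone is unveiled) and closure through the benzylic oxygen only, which the silyl ether on the primary oxygen secures.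

Step 6
Reactants: 15 {(3R,4S,5S)-4-{[(tert-butyldimethylsilyl)oxy]methyl}-5-(3,4,5-trimethoxyphenyl)oxolan-3-yl}(3,4,5-trimethoxyphenyl)methanone
Product: 16 (3,4,5-trimethoxyphenyl)[(3R,4S,5S)-4-(hydroxymethyl)-5-(3,4,5-trimethoxyphenyl)oxolan-3-yl]methanone (target)
Conditions: HF·pyridine, THF/pyridine, 0 °C → rt
Reagents that add atoms: none
Why: Fluoride cleavage of the primary silyl ether in a mildly acidic, non-basic medium, so that the β-alkoxy ketone should neither eliminate nor epimerise at C3.

Compound list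
1 | (tert-butyldimethylsilyloxy)acetaldehyde | CC(C)(C)[Si](C)(C)OCC=O | starting material
2 | ethyl acrylate | C=CC(=O)OCC | starting material
3 | ethyl 4-[(tert-butyldimethylsilyl)oxy]-3-hydroxy-2-methylidenebutanoate (racemic) | CCOC(=O)C(=C)C(O)CO[Si](C)(C)C(C)(C)C | intermediate
4 | ethyl 3-acetoxy-4-[(tert-butyldimethylsilyl)oxy]-2-methylidenebutanoate (racemic) | CCOC(=O)C(=C)C(OC(C)=O)CO[Si](C)(C)C(C)(C)C | intermediate
5 | ethyl (2E)-4-[(tert-butyldimethylsilyl)oxy]-2-[(4,4,5,5-tetramethyl-1,3,2-dioxaborolan-2-yl)methyl]but-2-enoate | CCOC(=O)/C(CB1OC(C)(C)C(C)(C)O1)=C/CO[Si](C)(C)C(C)(C)C | intermediate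
6 | 3,4,5-trimethoxybenzaldehyde | COc1cc(C=O)cc(OC)c1OC | starting material
7 | ethyl (3S,4S)-3-{[(tert-butyldimethylsilyl)oxy]methyl}-2-methylidene-4-[(pinacolboryl)oxy]-4-(3,4,5-trimethoxyphenyl)butanoate (borate ester, not isolated) | CCOC(=O)C(=C)[C@@H](CO[Si](C)(C)C(C)(C)C)[C@H](OB1OC(C)(C)C(C)(C)O1)c1cc(OC)c(OC)c(OC)c1 | intermediate
8 | ethyl (3S,4S)-3-{[(tert-butyldimethylsilyl)oxy]methyl}-4-hydroxy-2-methylidene-4-(3,4,5-trimethoxyphenyl)butanoate (syn hydroxy ester, not isolated) | CCOC(=O)C(=C)[C@@H](CO[Si](C)(C)C(C)(C)C)[C@H](O)c1cc(OC)c(OC)c(OC)c1 | intermediate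
9 | (4S,5S)-4-{[(tert-butyldimethylsilyl)oxy]methyl}-3-methylidene-5-(3,4,5-trimethoxyphenyl)oxolan-2-one (cis) | C=C1C(=O)O[C@H](c2cc(OC)c(OC)c(OC)c2)[C@@H]1CO[Si](C)(C)C(C)(C)C | intermediate
10 | 5-bromo-1,2,3-trimethoxybenzene | COc1cc(Br)cc(OC)c1OC | starting material
11 | 3,4,5-trimethoxyphenyllithium (not isolated) | COc1cc([Li])cc(OC)c1OC | intermediate
12 | lithium (4S,5S)-4-{[(tert-butyldimethylsilyl)oxy]methyl}-3-methylidene-2,5-bis(3,4,5-trimethoxyphenyl)oxolan-2-olate (hemiketal, C2 undefined, not isolated) | C=C1[C@@H](CO[Si](C)(C)C(C)(C)C)[C@@H](c2cc(OC)c(OC)c(OC)c2)OC1(O[Li])c1cc(OC)c(OC)c(OC)c1 | intermediate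
13 | (3S,4S)-3-{[(tert-butyldimethylsilyl)oxy]methyl}-4-hydroxy-2-methylidene-1,4-bis(3,4,5-trimethoxyphenyl)butan-1-one (not isolated) | C=C(C(=O)c1cc(OC)c(OC)c(OC)c1)[C@@H](CO[Si](C)(C)C(C)(C)C)[C@H](O)c1cc(OC)c(OC)c(OC)c1 | intermediate
14 | lithium enolate of 15, planar at oxolane C3 (not isolated) | [Li]OC(=C1CO[C@H](c2cc(OC)c(OC)c(OC)c2)[C@@H]1CO[Si](C)(C)C(C)(C)C)c1cc(OC)c(OC)c(OC)c1 | intermediate
15 | {(3R,4S,5S)-4-{[(tert-butyldimethylsilyl)oxy]methyl}-5-(3,4,5-trimethoxyphenyl)oxolan-3-yl}(3,4,5-trimethoxyphenyl)methanone | COc1cc(C(=O)[C@H]2CO[C@H](c3cc(OC)c(OC)c(OC)c3)[C@@H]2CO[Si](C)(C)C(C)(C)C)cc(OC)c1OC | intermediate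
16 | (3,4,5-trimethoxyphenyl)[(3R,4S,5S)-4-(hydroxymethyl)-5-(3,4,5-trimethoxyphenyl)oxolan-3-yl]methanone | COc1cc(C(=O)[C@H]2CO[C@H](c3cc(OC)c(OC)c(OC)c3)[C@@H]2CO)cc(OC)c1OC | target

Total step count: 6. Longest linear sequence: 6 steps (1 → 3 → 4 → 5 → 9 → 15 → 16).

Steps most likely to fail

Step 5. The 5-endo-trig closure may be slower than intermolecular Michael oligomerisation of the unveiled aryl vinyl ketone. The aryllithium may also add in the conjugate sense, or the silyl group may shift to the benzylic oxygen under alkoxide so that the primary oxygen closes the ring instead. The fallback uses known chemistry only, sets out from 9 and comes back at 15. DIBAL-H (CH2Cl2, −78 °C) reduces the lactone to the 2-methylene-1,4-diol F1. Selective sulfonylation of the primary allylic hydroxyl (TsCl, Et3N, Me3N·HCl cat., 0 °C) gives the monotosylate F2. NaH then closes the ring by Williamson etherification (5-exo-tet, benzylic C–O bond untouched) to the 4-methylideneoxolane F3. Hydroboration with 9-BBN gives the alkylborane F4, and NaOH/H2O2 gives the primary alcohol F5 (mixture at the new ring centre, without consequence). Dess–Martin oxidation gives the aldehyde F6. Aryllithium 11 (from 10 and n-BuLi) adds to F6 and gives the diaryl carbinol F7, which makes the same aryl–carbon bond at the alcohol oxidation level. A second Dess–Martin oxidation gives ketone 15 together with its all-cis C3 epimer F8, and DBU (CH2Cl2, rt) equilibrates the mixture to 15.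

Step 4. Facial discrimination by the acid may be weak with the ester-deactivated, γ-substituted boronate, and an uncatalysed background pathway at the temperature needed would erode the enantiomeric purity; the chair transition state should still give the cis series. The fallback sets out from 5 and 6 and comes back at 9. The allylboration is run thermally without catalyst (toluene, 80 °C) and lactonised as before. This gives racemic material: 7, 8 and 9 together with the enantiomeric borate ester F9, the enantiomeric hydroxy ester F10 and the enantiomeric lactone F11. Lactone 9 is then separated from F11 by preparative supercritical-fluid chromatography on a polysaccharide chiral stationary phase.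

Step 6. If the medium turns basic during desilylation, the β-alkoxy ketone may undergo β-elimination (retro-oxa-Michael) and re-close through the newly freed primary hydroxyl, or epimerise at C3. The fallback sets out from 15 and comes back at 16. NaBH4 (MeOH, 0 °C) removes the acidifying carbonyl and gives the carbinol F12 (new carbinol centre without consequence). TBAF (THF) then gives the diol F13. Activated MnO2 (CH2Cl2, rt) oxidises only the benzylic secondary alcohol and gives 16.

Further compounds
F1 | step 5 | (1S,2S)-2-{[(tert-butyldimethylsilyl)oxy]methyl}-3-methylidene-1-(3,4,5-trimethoxyphenyl)butane-1,4-diol | C=C(CO)[C@@H](CO[Si](C)(C)C(C)(C)C)[C@H](O)c1cc(OC)c(OC)c(OC)c1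
F2 | step 5 | (3S,4S)-3-{[(tert-butyldimethylsilyl)oxy]methyl}-4-hydroxy-2-methylidene-4-(3,4,5-trimethoxyphenyl)butyl 4-methylbenzenesulfonate | C=C(COS(=O)(=O)c1ccc(C)cc1)[C@@H](CO[Si](C)(C)C(C)(C)C)[C@H](O)c1cc(OC)c(OC)c(OC)c1
F3 | step 5 | tert-butyldimethyl{[(2S,3S)-4-methylidene-2-(3,4,5-trimethoxyphenyl)oxolan-3-yl]methoxy}silane | C=C1CO[C@H](c2cc(OC)c(OC)c(OC)c2)[C@@H]1CO[Si](C)(C)C(C)(C)C
F4 | step 5 | 9-{[(4S,5S)-4-{[(tert-butyldimethylsilyl)oxy]methyl}-5-(3,4,5-trimethoxyphenyl)oxolan-3-yl]methyl}-9-borabicyclo[3.3.1]nonane (C3 epimers) | C1CC2CCCC(C1)B2CC1CO[C@H](c3cc(OC)c(OC)c(OC)c3)[C@@H]1CO[Si](C)(C)C(C)(C)C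
F5 | step 5 | [(4S,5S)-4-{[(tert-butyldimethylsilyl)oxy]methyl}-5-(3,4,5-trimethoxyphenyl)oxolan-3-yl]methanol (C3 epimers) | OCC1CO[C@H](c2cc(OC)c(OC)c(OC)c2)[C@@H]1CO[Si](C)(C)C(C)(C)C
F6 | step 5 | (4S,5S)-4-{[(tert-butyldimethylsilyl)oxy]methyl}-5-(3,4,5-trimethoxyphenyl)oxolane-3-carbaldehyde (C3 epimers) | O=CC1CO[C@H](c2cc(OC)c(OC)c(OC)c2)[C@@H]1CO[Si](C)(C)C(C)(C)C
F7 | step 5 | [(4S,5S)-4-{[(tert-butyldimethylsilyl)oxy]methyl}-5-(3,4,5-trimethoxyphenyl)oxolan-3-yl](3,4,5-trimethoxyphenyl)methanol (mixture at C3 and at the carbinol carbon) | OC(c1cc(OC)c(OC)c(OC)c1)C1CO[C@H](c2cc(OC)c(OC)c(OC)c2)[C@@H]1CO[Si](C)(C)C(C)(C)C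
F8 | step 5 | {(3S,4S,5S)-4-{[(tert-butyldimethylsilyl)oxy]methyl}-5-(3,4,5-trimethoxyphenyl)oxolan-3-yl}(3,4,5-trimethoxyphenyl)methanone (all-cis C3 epimer of 15) | COc1cc(C(=O)[C@@H]2CO[C@H](c3cc(OC)c(OC)c(OC)c3)[C@@H]2CO[Si](C)(C)C(C)(C)C)cc(OC)c1OC
F9 | step 4 | ethyl (3R,4R)-3-{[(tert-butyldimethylsilyl)oxy]methyl}-2-methylidene-4-[(pinacolboryl)oxy]-4-(3,4,5-trimethoxyphenyl)butanoate (enantiomer of 7) | CCOC(=O)C(=C)[C@H](CO[Si](C)(C)C(C)(C)C)[C@@H](OB1OC(C)(C)C(C)(C)O1)c1cc(OC)c(OC)c(OC)c1
F10 | step 4 | ethyl (3R,4R)-3-{[(tert-butyldimethylsilyl)oxy]methyl}-4-hydroxy-2-methylidene-4-(3,4,5-trimethoxyphenyl)butanoate (enantiomer of 8) | CCOC(=O)C(=C)[C@H](CO[Si](C)(C)C(C)(C)C)[C@@H](O)c1cc(OC)c(OC)c(OC)c1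
F11 | step 4 | (4R,5R)-4-{[(tert-butyldimethylsilyl)oxy]methyl}-3-methylidene-5-(3,4,5-trimethoxyphenyl)oxolan-2-one (enantiomer of 9) | C=C1C(=O)O[C@@H](c2cc(OC)c(OC)c(OC)c2)[C@H]1CO[Si](C)(C)C(C)(C)C
F12 | step 6 | [(3R,4S,5S)-4-{[(tert-butyldimethylsilyl)oxy]methyl}-5-(3,4,5-trimethoxyphenyl)oxolan-3-yl](3,4,5-trimethoxyphenyl)methanol (carbinol carbon undefined) | OC(c1cc(OC)c(OC)c(OC)c1)[C@H]1CO[C@H](c2cc(OC)c(OC)c(OC)c2)[C@@H]1CO[Si](C)(C)C(C)(C)C
F13 | step 6 | [(3R,4S,5S)-4-(hydroxymethyl)-5-(3,4,5-trimethoxyphenyl)oxolan-3-yl](3,4,5-trimethoxyphenyl)methanol (carbinol carbon undefined) | OC(c1cc(OC)c(OC)c(OC)c1)[C@H]1CO[C@H](c2cc(OC)c(OC)c(OC)c2)[C@@H]1CO
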